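The numbers in the tables stem from a simulated flask on assumed constants, and the scatter is random.

Count E first: every Q that enters D or Z costs one E, every G costs one more, and Q in L costs none. So E used is (1 + g) times the Q charge, with g the fraction of charged Q standing as G.

| flask | Q | E | remark | time |
|---|---|---|---|---|
| summer | 0.020 M | 0.040 M | run made earlier |  |
| spring | 0.020 M | 0.076 M | run made earlier |  |
| theta | 0.020 M | 0.0300 M |  | 3.0 min |
| zeta | 0.020 M | 0.0600 M |  | 3.0 min |

- summer (time / s: G / %, Z / %): 20.0: 15.9, 21.8; 40.0: 27.4, 15.0; 60.0: 33.1, 10.0; 80.0: 37.6, 7.2; 120: 42.2, 3.3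
- spring (time / s: G / %, Z / %): 10.0: 20.6, 20.5; 25.0: 38.0, 7.0; 40.0: 44.4, 2.6; 60.0: 48.8, 0.5; 90.0: 52.8, 0; 120: 56.7, 0.1

(scatter of a reading: 0.5 percentage points)

- a species is counted by the Q in it: one L counts as two
- steps thought possible: Q + E -> D + J; 2 Q -> L; E + D -> G + J; Q + E -> Z + J; E + Z -> G + J

- which of these holds the largest part of the Q at the end of theta (Q / D / G / Z)
- which of these holds the largest part of the Q at the end of zeta (Q / D / G / Z)
- final G in zeta, as a percentage of the Q charged

1. Read the split (selectivity factor). The part outside G and Z is 54.5% in summer at 120 s and 55.0% in spring at 25.0 s. Take 55.0% as the D made, with L counted in it.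

2. Read the leak from D to G. In spring, G rises from 48.8% to 56.7% between 60.0 s and 120 s. Mean G there is 52.8%, so the balance leaves 59.8% of spring's E. That gives 0.0613 L mol⁻¹ s⁻¹. Doubt: each end carries 0.5 percentage points of scatter on a rise of 7.9 points, so keep it as a reading.

3. Go to logarithms. Try g = 0.5 in zeta: 50.0% of E stands, and D would lose one power of ten in 20.8 min. D then ends at 39.5%, so G is near 60.5%.

4. Objection: that G exceeds the g assumed, so less E stands. Recompute: 46.5% of E gives the decade time of D, the time for one power of ten, 22.4 min. Then D is 40.4% and G 59.6%, which still puts G first in zeta.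

5. Theta: E stands at 33.3% once Q has gone to D and Z, and at 3.33% once Z has gone to G as well. Take the midpoint, 18.3%: the decade time of D in theta is 114 min, so D ends near 51.8%. Objection: D falls as G rises, and L stands inside that D. Count all the rest as G, with Z in it: that gives 48.2%, so I expect D first in theta, ahead by 3.6 points, as an estimate.

The forecast says D, G and 57%, on the ground that in theta “Z uses nearly all of it”. Its G is lower than mine by 2.6 points.

The flasks give D in theta, and G with G at 56.5% in zeta.

    Q + E → D + J (k = 3.24 L mol⁻¹ s⁻¹)
    2 Q → L (k = 0.187 L mol⁻¹ s⁻¹)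
    E + D → G + J (k = 0.0586 L mol⁻¹ s⁻¹)
    Q + E → Z + J (k = 2.24 L mol⁻¹ s⁻¹)
    E + Z → G + J (k = 1.55 L mol⁻¹ s⁻¹)

In zeta, half the turnover into D is done by 2.31 s, while D takes 27.0 min to go from 42.2% to 4.45%, which is 0.977 of a power of ten, with E falling to 35.7%. The reckoned 22.4 min stands against the 3.0 min of the reading.

A neighbour of zeta, with 0.012 M of Q: 68.1% of E gives a decade time of 15.3 min, shorter, and D of 35.0%. Computed, that flask holds D 37.9% and G 61.4%.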